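**Retrosynthetic overview**
- Target 13 goes back to 3-[14-(3-methoxyphenyl)tetradecyl]phenol 8: the two C5–O bonds, one on ring A (the anisole ring) and one on ring B (the later resorcinol ring), are made last and together from two aryl C–H bonds by borylation/oxidation in one flask.
- The OMe/OH difference between the rings is bought, not made: ring A comes from 3-bromoanisole 3, ring B from 3-bromophenol 6.
- 8 goes back to alkene 5 and 6 (hydroboration with 9-BBN 2, then B-alkyl Suzuki–Miyaura coupling at the ring B end of the chain).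
- 5 goes back to tetradeca-1,13-diene 1 (used in excess, hydroborated once) and 3 (same coupling at the ring A end).
- No ring is built: both benzene rings and the C14 chain are bought; ring A is attached first, ring B second.

Assumption: the target SMILES has no stereocentre and no stereogenic double bond, so the compound is achiral and is made exactly as drawn without any stereocontrol.

**Step 1**
Reactants: 1 tetradeca-1,13-diene (4 equiv); 2 9-borabicyclo[3.3.1]nonane (9-BBN, 1.0 equiv); 3 1-bromo-3-methoxybenzene (3-bromoanisole, 0.9 equiv)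
Product: 5 1-methoxy-3-(tetradec-13-en-1-yl)benzene, via alkylborane 4 (not isolated)
Conditions: 2 (0.5 M in THF) added slowly to 1, THF, 0 °C to rt, 6 h; then 3, Pd(dppf)Cl2·CH2Cl2 (3 mol%), aq K3PO4 (3 M, 3 equiv), THF/DMF, 60 °C, 12 h; excess 1 recovered by vacuum distillation
Reagents that add atoms: none
Why: 9-BBN adds anti-Markovnikov to a terminal alkene and, with the diene in fourfold excess, about 87% of the boron ends up in the mono-adduct 4, whose primary B-alkyl group transmetalates to the arylpalladium bromide formed from 3 and zerovalent palladium (B-alkyl Suzuki–Miyaura coupling) while the second terminal alkene stays untouched; no stereocentre is formed.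

**Step 2**
Reactants: 5 1-methoxy-3-(tetradec-13-en-1-yl)benzene (1.0 equiv); 2 9-BBN (1.2 equiv); 6 3-bromophenol (1.3 equiv)
Product: 8 3-[14-(3-methoxyphenyl)tetradecyl]phenol, via alkylborane 7 (not isolated)
Conditions: 2, THF, 0 °C to rt, 6 h; then 6, Pd(OAc)2 (2 mol%), SPhos (4 mol%), aq K3PO4 (3 M, 4 equiv), THF, 65 °C, 14 h; dilute HCl work-up
Reagents that add atoms: none
Why: the same hydroboration/B-alkyl Suzuki–Miyaura sequence closes the C14 link, the electron-rich biarylphosphine SPhos keeping oxidative addition fast for the bromophenoxide that 6 forms in base, so that the phenol needs no protecting group; no stereocentre is formed.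

**Step 3**
Reactants: 8 3-[14-(3-methoxyphenyl)tetradecyl]phenol (1.0 equiv); 9 pinacolborane (HBpin, 1.3 equiv); 10 bis(pinacolato)diboron (B2pin2, 1.5 equiv)
Product: 13 5-[14-(3-hydroxy-5-methoxyphenyl)tetradecyl]benzene-1,3-diol, via aryloxyborane 11 (not isolated), via triboryl compound 12 (not isolated)
Conditions: 9, [Ir(cod)(OMe)]2 (2 mol%), 3,4,7,8-tetramethyl-1,10-phenanthroline (tmphen, 4 mol%), THF, rt to 50 °C, 1 h (H2 evolves); then 10, 80 °C, 16 h; evaporate; then Oxone (2KHSO5·KHSO4·K2SO4, 2.5 equiv), acetone/H2O 1:1, 0 °C to rt, 15 min; aq NaHSO3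
Reagents that add atoms: Oxone (active salt potassium peroxymonosulfate, KHSO5), [K+].[O-]S(=O)(=O)OO
Why: Proposed new method: a one-flask twofold meta C–H hydroxylation of a bis-arene that carries a free phenol. HBpin first turns the acidic O–H of 8 into the bulky aryloxy–Bpin ester 11 with loss of H2. The trivalent iridium tris(boryl) complex of tmphen then cleaves, on each 1,3-disubstituted ring, the only aromatic C–H that has no ortho neighbour (C5 of ring A and C5 of ring B; C2, C4 and C6 are flanked by the chain, OMe or OBpin) by oxidative addition and C–B reductive elimination, giving 12. Oxone turns each C–B bond into C–O by peroxide attack on boron and 1,2-aryl shift, and water strips the O–B mask. The closest known reaction type is the one-pot iridium-catalysed C–H borylation/Oxone oxidation of 1,3-disubstituted arenes to 3,5-disubstituted phenols; it has not been shown twofold on two different rings of one molecule, nor on a phenol masked in the flask as its O–Bpin ester, a group otherwise known to favour ortho borylation when no unhindered meta C–H is on offer. No stereocentre is formed.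

**Compound list**
1 | tetradeca-1,13-diene | C=CCCCCCCCCCCCC=C | starting material
2 | 9-borabicyclo[3.3.1]nonane (9-BBN) | B1C2CCCC1CCC2 | starting material
3 | 1-bromo-3-methoxybenzene (3-bromoanisole) | COc1cccc(Br)c1 | starting material
4 | 9-(tetradec-13-en-1-yl)-9-borabicyclo[3.3.1]nonane | C=CCCCCCCCCCCCCB1C2CCCC1CCC2 | intermediate
5 | 1-methoxy-3-(tetradec-13-en-1-yl)benzene | COc1cccc(CCCCCCCCCCCCC=C)c1 | intermediate
6 | 3-bromophenol | Oc1cccc(Br)c1 | starting material
7 | 9-[14-(3-methoxyphenyl)tetradecyl]-9-borabicyclo[3.3.1]nonane | COc1cccc(CCCCCCCCCCCCCCB2C3CCCC2CCC3)c1 | intermediate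
8 | 3-[14-(3-methoxyphenyl)tetradecyl]phenol | COc1cccc(CCCCCCCCCCCCCCc2cccc(O)c2)c1 | intermediate
9 | 4,4,5,5-tetramethyl-1,3,2-dioxaborolane (pinacolborane, HBpin) | CC1(C)OBOC1(C)C | starting material
10 | bis(pinacolato)diboron (B2pin2) | CC1(C)OB(OC1(C)C)B1OC(C)(C)C(C)(C)O1 | starting material
11 | 2-{3-[14-(3-methoxyphenyl)tetradecyl]phenoxy}-4,4,5,5-tetramethyl-1,3,2-dioxaborolane | COc1cccc(CCCCCCCCCCCCCCc2cccc(OB3OC(C)(C)C(C)(C)O3)c2)c1 | intermediate
12 | 2-[3-methoxy-5-(14-{3-(4,4,5,5-tetramethyl-1,3,2-dioxaborolan-2-yl)-5-[(4,4,5,5-tetramethyl-1,3,2-dioxaborolan-2-yl)oxy]phenyl}tetradecyl)phenyl]-4,4,5,5-tetramethyl-1,3,2-dioxaborolane | COc1cc(B2OC(C)(C)C(C)(C)O2)cc(CCCCCCCCCCCCCCc2cc(OB3OC(C)(C)C(C)(C)O3)cc(B3OC(C)(C)C(C)(C)O3)c2)c1 | intermediate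
13 | 5-[14-(3-hydroxy-5-methoxyphenyl)tetradecyl]benzene-1,3-diol (achiral) | COc1cc(O)cc(CCCCCCCCCCCCCCc2cc(O)cc(O)c2)c1 | target

**Totals**
Total step count: 3. Longest linear sequence: 3.

**Steps most likely to fail**

Step 3 (the proposed new step). The risks are partial ortho borylation at C4 of ring B through attraction between the OBpin group and the ligand, an incomplete second borylation, and over-oxidation of the electron-rich resorcinol by Oxone. The fallback uses only known chemistry and sets out from 8. The phenol is silylated (TIPSCl, imidazole, DMF, rt) to give triisopropyl{3-[14-(3-methoxyphenyl)tetradecyl]phenoxy}silane F4, in which the bulky silyl ether is a purely steric substituent. The established borylation of 1,3-disubstituted arenes ([Ir(cod)(OMe)]2, 4,4'-di-tert-butyl-2,2'-bipyridine, B2pin2, THF, 80 °C) then gives the bis(boronate) triisopropyl{3-[14-(3-methoxy-5-Bpin-phenyl)tetradecyl]-5-Bpin-phenoxy}silane F5 (Bpin = 4,4,5,5-tetramethyl-1,3,2-dioxaborolan-2-yl). Oxone in acetone/water converts it into 3-[14-(3-hydroxy-5-methoxyphenyl)tetradecyl]-5-[(triisopropylsilyl)oxy]phenol F6, and Bu4NF in THF removes the silyl group. The fallback comes back to the route at 13.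

Step 2. The risk is that the bromophenoxide couples slowly, so that protodeboronation or β-hydride elimination of the alkylborane takes over. The fallback sets out from 5, again through borane 7, and brings ring B in as its benzyl ether. Coupling with 1-(benzyloxy)-3-bromobenzene (Pd(dppf)Cl2·CH2Cl2, aq K3PO4, THF/DMF, 60 °C) gives 1-(benzyloxy)-3-[14-(3-methoxyphenyl)tetradecyl]benzene F3. Hydrogenolysis (H2, 10% Pd/C, EtOAc/EtOH, rt) frees the phenol, and the fallback comes back to the route at 8.

Step 1. The risk is the statistical single hydroboration of the diene: the doubly arylated by-product has to be separated and the yield on 9-BBN is capped. The fallback gives up the symmetric diene for a chain with two different ends and sets out from 3. Magnesium in THF gives 3-methoxyphenylmagnesium bromide F1. Copper-catalysed alkylation (Li2CuCl4, 3 mol%, THF/NMP, 0 °C) with a fourfold excess of 1,11-dibromoundecane gives 1-(11-bromoundecyl)-3-methoxybenzene F2. Displacement of the remaining bromide with allylmagnesium bromide (CuI, 5 mol%, THF, 0 °C to rt) adds the last three carbons, and the fallback comes back to the route at 5.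

**Further compounds**
F1 | step 1 | 3-methoxyphenylmagnesium bromide | COc1cccc([Mg]Br)c1
F2 | step 1 | 1-(11-bromoundecyl)-3-methoxybenzene | COc1cccc(CCCCCCCCCCCBr)c1
F3 | step 2 | 1-(benzyloxy)-3-[14-(3-methoxyphenyl)tetradecyl]benzene | COc1cccc(CCCCCCCCCCCCCCc2cccc(OCc3ccccc3)c2)c1
F4 | step 3 | triisopropyl{3-[14-(3-methoxyphenyl)tetradecyl]phenoxy}silane | COc1cccc(CCCCCCCCCCCCCCc2cccc(O[Si](C(C)C)(C(C)C)C(C)C)c2)c1
F5 | step 3 | triisopropyl{3-[14-(3-methoxy-5-(4,4,5,5-tetramethyl-1,3,2-dioxaborolan-2-yl)phenyl)tetradecyl]-5-(4,4,5,5-tetramethyl-1,3,2-dioxaborolan-2-yl)phenoxy}silane | COc1cc(B2OC(C)(C)C(C)(C)O2)cc(CCCCCCCCCCCCCCc2cc(O[Si](C(C)C)(C(C)C)C(C)C)cc(B3OC(C)(C)C(C)(C)O3)c2)c1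
F6 | step 3 | 3-[14-(3-hydroxy-5-methoxyphenyl)tetradecyl]-5-[(triisopropylsilyl)oxy]phenol | COc1cc(O)cc(CCCCCCCCCCCCCCc2cc(O)cc(O[Si](C(C)C)(C(C)C)C(C)C)c2)c1
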